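The 1,3-diol C2(OH)–C1–C1'(OH) is treated as the syn aldol of a 2-tetralone, a relationship that a cyclic enolate does not deliver, and is unveiled by a stereospecific semipinacol ring enlargement. An indan-1-ol carrying a (2S,3S)-cis-alkynyl epoxide on its carbinol carbon rearranges under BF3·OEt2: the electron-rich aryl carbon (future C8a) shifts from the carbinol carbon (future C2) to the neighbouring epoxide carbon (future C1) with inversion, so the five-membered ring becomes ring B of the tetralin while C1 and C1' are fixed in one operation. Chelation-controlled reduction then relays C2, and Sonogashira arylation followed by trans-hydroalumination completes the (E)-styryl arm.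

Key step: step 5

Remark on the chemistry (assumption): C1–C8a denote the tetralin atoms of the target and C1' the side-chain carbinol carbon. The sense of induction of the glucose-derived spiro-oxazolidinone ketone on a Z-enyne is taken from the spiro transition-state model with the alkyne next to the oxazolidinone. On that model the L-glucose-derived antipode should give the (2S,3S)-epoxide; if the sense were the reverse, the D-glucose-derived ketone would take its place.

Step 1
Reactants: 1 5,6-dimethoxy-1-indanone; 2 ethynylmagnesium bromide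
Product: 3 1-ethynyl-5,6-dimethoxy-2,3-dihydro-1H-inden-1-ol (racemic)
Conditions: HC≡CMgBr (1.5 equiv), LaCl3·2LiCl (0.3 equiv), THF, 0 °C to rt; sat. aq. NH4Cl
Reagents that add atoms: ethynylmagnesium bromide, C#C[Mg]Br
Why: Grignard 1,2-addition of an alkynyl nucleophile, with LaCl3·2LiCl favouring addition over enolization of the electron-rich indanone; the carbinol centre is racemic, which is harmless because it becomes the carbonyl carbon in step 5.

Step 2
Reactants: 3 1-ethynyl-5,6-dimethoxy-2,3-dihydro-1H-inden-1-ol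
Product: 5 1-[(Z)-2-iodoethenyl]-5,6-dimethoxy-2,3-dihydro-1H-inden-1-ol (racemic), via cyclic sodium vinylalanate 4 (not isolated)
Conditions: NaAlH2(OCH2CH2OMe)2 (Red-Al, 2.2 equiv), THF, 0 °C to rt; EtOAc; then I2, −78 to 0 °C; aq. Na2S2O3, aq. KNaC4H4O6
Reagents that add atoms: iodine, II
Why: Hydroxyl-directed trans-hydroalumination of the propargylic alcohol places aluminium on the terminal carbon, cis to the carbinol in a five-membered alanate, and iodinolysis with retention should give the Z-iodoalkene (Red-Al/I2 protocol).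

Step 3
Reactants: 5 1-[(Z)-2-iodoethenyl]-5,6-dimethoxy-2,3-dihydro-1H-inden-1-ol; 6 ethynyl(trimethyl)silane
Product: 7 5,6-dimethoxy-1-[(Z)-4-(trimethylsilyl)but-1-en-3-yn-1-yl]-2,3-dihydro-1H-inden-1-ol (racemic)
Conditions: PdCl2(PPh3)2 (3 mol %), CuI (6 mol %), Et3N, THF, rt
Reagents that add atoms: ethynyl(trimethyl)silane, C#C[Si](C)(C)C
Why: Sonogashira coupling of a vinyl iodide proceeds with retention of the Z geometry at room temperature, where the tertiary Z-enynol should not yet cycloisomerize.

Step 4
Reactants: 7 5,6-dimethoxy-1-[(Z)-4-(trimethylsilyl)but-1-en-3-yn-1-yl]-2,3-dihydro-1H-inden-1-ol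
Product: 8 5,6-dimethoxy-1-{(2S,3S)-3-[(trimethylsilyl)ethynyl]oxiran-2-yl}-2,3-dihydro-1H-inden-1-ol (cis-epoxide, both epimers at the carbinol carbon)
Conditions: L-glucose-derived N-(4-methylphenyl) spiro-oxazolidinone ketone (30 mol %), Oxone (2KHSO5·KHSO4·K2SO4), K2CO3, Bu4NHSO4, DME/CH2(OMe)2, aq. K2CO3–AcOH buffer, −10 to 0 °C
Reagents that add atoms: potassium peroxymonosulfate (the oxidant in Oxone), [K+].[O-]S(=O)(=O)OO
Why: Shi-type dioxirane epoxidation of a conjugated Z-enyne is stereospecifically cis, and the catalyst, which places the alkyne next to its oxazolidinone, should choose the same alkene face in both enantiomers of 7; the two carbinol epimers of 8 converge in step 5.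

Step 5
Reactants: 8 5,6-dimethoxy-1-{(2S,3S)-3-[(trimethylsilyl)ethynyl]oxiran-2-yl}-2,3-dihydro-1H-inden-1-ol
Product: 9 (1R)-1-[(1R)-1-hydroxy-3-(trimethylsilyl)prop-2-yn-1-yl]-6,7-dimethoxy-3,4-dihydronaphthalen-2(1H)-one
Conditions: BF3·OEt2 (1.1 equiv), CH2Cl2, −78 °C; Et3N then sat. aq. NaHCO3 at −78 °C
Reagents that add atoms: none
Why: BF3 binds the epoxide oxygen, and the C7a–C1 aryl bond of the indane, antiperiplanar to the breaking C–O bond at the epoxide carbon next to the carbinol, shifts to that carbon through a phenonium-like bridged transition state while the carbinol oxygen closes to the C=O (semipinacol rearrangement of a 2,3-epoxy alcohol, the epoxide counterpart of a Tiffeneau–Demjanov ring enlargement). Ring B is not closed end to end: it forms by a 1,2-shift that inserts the former epoxide carbon between C8a and the carbonyl carbon, so the five-membered ring grows by one atom. C1 is set by inversion at the migration terminus, controlled by the epoxide configuration, and C1' keeps its epoxide C–O bond, so the (2S,3S)-cis-epoxide should give the (1R,1'R) syn aldol. Aryl rather than methylene migration is secured by the methoxy group para to the migrating carbon and by a monodentate Lewis acid that lets either carbinol epimer place the aryl group anti to the leaving oxygen, so both epimers of 8 should converge on 9. Cleavage of the propargylic C–O bond is disfavoured because a silylalkyne stabilises a cation poorly and offers no anchimeric help. The ketone is epimerizable at C1 and prone to retro-aldol cleavage, hence the cold quench and direct use of the crude product in step 6.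

Step 6
Reactants: 9 (1R)-1-[(1R)-1-hydroxy-3-(trimethylsilyl)prop-2-yn-1-yl]-6,7-dimethoxy-3,4-dihydronaphthalen-2(1H)-one
Product: 12 (1S,2R)-1-[(1R)-1-hydroxyprop-2-yn-1-yl]-6,7-dimethoxy-1,2,3,4-tetrahydronaphthalen-2-ol, via diethylboron chelate 10 (not isolated), via silyl diol 11 (not isolated)
Conditions: Et2BOMe (1.2 equiv), THF/MeOH 4:1, −78 °C; NaBH4, −78 °C; then K2CO3, MeOH, rt
Reagents that add atoms: none
Why: Narasaka–Prasad reduction: the boron chelate is locked with the alkynyl group equatorial and the C1–C8a bond axial, external hydride attacks C2 axially anti to that bond to give the 1,3-syn diol, which is the cis-1,2 arrangement on ring B (2R), and K2CO3/MeOH then releases boron and cleaves the C–Si bond.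

Step 7
Reactants: 12 (1S,2R)-1-[(1R)-1-hydroxyprop-2-yn-1-yl]-6,7-dimethoxy-1,2,3,4-tetrahydronaphthalen-2-ol; 13 4-iodophenol
Product: 14 (1S,2R)-1-[(1R)-1-hydroxy-3-(4-hydroxyphenyl)prop-2-yn-1-yl]-6,7-dimethoxy-1,2,3,4-tetrahydronaphthalen-2-ol
Conditions: PdCl2(PPh3)2 (5 mol %), CuI (10 mol %), Et3N, DMF (degassed), rt to 40 °C
Reagents that add atoms: 4-iodophenol, Oc1ccc(I)cc1
Why: Sonogashira coupling of a terminal alkyne with an aryl iodide tolerates the free phenol and the diol and touches no stereocentre.

Step 8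
Reactants: 14 (1S,2R)-1-[(1R)-1-hydroxy-3-(4-hydroxyphenyl)prop-2-yn-1-yl]-6,7-dimethoxy-1,2,3,4-tetrahydronaphthalen-2-ol
Product: 15 (1S,2R)-1-[(1S,2E)-1-hydroxy-3-(4-hydroxyphenyl)prop-2-en-1-yl]-6,7-dimethoxy-1,2,3,4-tetrahydronaphthalen-2-ol
Conditions: NaAlH2(OCH2CH2OMe)2 (Red-Al, 6 equiv), THF, 0 °C to rt; aq. KNaC4H4O6 (neutral work-up)
Reagents that add atoms: none
Why: Trans-hydroalumination of the propargylic alkoxide by Red-Al (hydride to the carbon next to the carbinol, aluminium on the aryl-bearing carbon) and protonolysis with retention should give the E-allylic alcohol only; the descriptor at C1' changes from R to S because the alkenyl group ranks below C1, not because the centre is touched.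

Compound list
1 | 5,6-dimethoxy-1-indanone | COc1cc2CCC(=O)c2cc1OC | starting material
2 | ethynylmagnesium bromide | C#C[Mg]Br | starting material
3 | 1-ethynyl-5,6-dimethoxy-2,3-dihydro-1H-inden-1-ol (racemic) | COc1cc2CCC(O)(C#C)c2cc1OC | intermediate
4 | cyclic sodium vinylalanate of 3 (spiro oxaaluminacyclopentene, two 2-methoxyethoxy ligands on aluminium) | [Na+].COCCO[Al-]1(OCCOC)OC2(CCc3cc(OC)c(OC)cc32)C=C1 | intermediate
5 | 1-[(Z)-2-iodoethenyl]-5,6-dimethoxy-2,3-dihydro-1H-inden-1-ol (racemic) | COc1cc2CCC(O)(/C=C\I)c2cc1OC | intermediate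
6 | ethynyl(trimethyl)silane | C#C[Si](C)(C)C | starting material
7 | 5,6-dimethoxy-1-[(Z)-4-(trimethylsilyl)but-1-en-3-yn-1-yl]-2,3-dihydro-1H-inden-1-ol (racemic) | COc1cc2CCC(O)(/C=C\C#C[Si](C)(C)C)c2cc1OC | intermediate
8 | 5,6-dimethoxy-1-{(2S,3S)-3-[(trimethylsilyl)ethynyl]oxiran-2-yl}-2,3-dihydro-1H-inden-1-ol (cis-epoxide; carbinol carbon unspecified, both epimers) | COc1cc2CCC(O)([C@H]3O[C@H]3C#C[Si](C)(C)C)c2cc1OC | intermediate
9 | (1R)-1-[(1R)-1-hydroxy-3-(trimethylsilyl)prop-2-yn-1-yl]-6,7-dimethoxy-3,4-dihydronaphthalen-2(1H)-one | COc1cc2c(cc1OC)[C@H]([C@@H](O)C#C[Si](C)(C)C)C(=O)CC2 | intermediate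
10 | O-diethylboryl chelate of 9 (boron bound to the C1' oxygen and coordinated by the C2 carbonyl) | COc1cc2c(cc1OC)[C@H]([C@@H](OB(CC)CC)C#C[Si](C)(C)C)C(=O)CC2 | intermediate
11 | (1S,2R)-1-[(1R)-1-hydroxy-3-(trimethylsilyl)prop-2-yn-1-yl]-6,7-dimethoxy-1,2,3,4-tetrahydronaphthalen-2-ol | COc1cc2c(cc1OC)[C@H]([C@@H](O)C#C[Si](C)(C)C)[C@H](O)CC2 | intermediate
12 | (1S,2R)-1-[(1R)-1-hydroxyprop-2-yn-1-yl]-6,7-dimethoxy-1,2,3,4-tetrahydronaphthalen-2-ol | COc1cc2c(cc1OC)[C@H]([C@@H](O)C#C)[C@H](O)CC2 | intermediate
13 | 4-iodophenol | Oc1ccc(I)cc1 | starting material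
14 | (1S,2R)-1-[(1R)-1-hydroxy-3-(4-hydroxyphenyl)prop-2-yn-1-yl]-6,7-dimethoxy-1,2,3,4-tetrahydronaphthalen-2-ol | COc1cc2c(cc1OC)[C@H]([C@@H](O)C#Cc1ccc(O)cc1)[C@H](O)CC2 | intermediate
15 | (1S,2R)-1-[(1S,2E)-1-hydroxy-3-(4-hydroxyphenyl)prop-2-en-1-yl]-6,7-dimethoxy-1,2,3,4-tetrahydronaphthalen-2-ol | COc1cc2c(cc1OC)[C@H]([C@@H](O)/C=C/c1ccc(O)cc1)[C@H](O)CC2 | target

Total step count: 8. Longest linear sequence: 8 steps (from 1).

Steps most likely to fail

Step 5. The epoxide may ionize at its propargylic carbon instead of accepting the aryl shift, the ring methylene may migrate in one carbinol epimer, or the ketone may epimerize at C1 or undergo retro-aldol cleavage before it is reduced. The fallback keeps a one-carbon ring enlargement of the indanone but moves the stereocontrol to later steps; it sets out from 1 and comes back at 12. Homologation of 1 with ethyl diazoacetate (BF3·OEt2, CH2Cl2, 0 °C), with migration of the electron-rich aryl carbon, should give ethyl 6,7-dimethoxy-2-oxo-1,2,3,4-tetrahydronaphthalene-1-carboxylate F1. Noyori-type transfer hydrogenation with dynamic kinetic resolution (RuCl(p-cymene)[TsDPEN], the antipode that gives the 2R carbinol, HCO2H/Et3N) should give the cis ester ethyl (1S,2R)-2-hydroxy-6,7-dimethoxy-1,2,3,4-tetrahydronaphthalene-1-carboxylate F2. Amidation (MeNHOMe·HCl, iPrMgCl, THF, −20 °C) leads to (1S,2R)-2-hydroxy-N,6,7-trimethoxy-N-methyl-1,2,3,4-tetrahydronaphthalene-1-carboxamide F3, and LiC≡CSiMe3 (THF, −78 °C) to 1-[(1S,2R)-2-hydroxy-6,7-dimethoxy-1,2,3,4-tetrahydronaphthalen-1-yl]-3-(trimethylsilyl)prop-2-yn-1-one F4. Narasaka–Prasad reduction (Et2BOMe, NaBH4, THF/MeOH, −78 °C) then relays C1' from C2 as the 1,3-syn diol 11, and K2CO3/MeOH gives 12.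

Step 4. The dioxirane may show poor facial selectivity toward one enantiomer of racemic 7 (a mismatched pair), which would erode the enantiomeric purity of 9 after the two epimers converge; partial loss of the silyl group is a lesser concern. The fallback replaces the stereoconvergent dioxirane epoxidation by a hydroxyl-directed, catalyst-controlled epoxidation with kinetic resolution. Hf(OtBu)4 with a chiral bishydroxamic acid ligand derived from trans-1,2-diaminocyclohexane and cumene hydroperoxide (toluene, 0 °C) is stopped near half conversion. It sets out from 7 and comes back at 8, obtained as a single carbinol epimer of the (2S,3S)-epoxide; it makes no compound beyond the list (F0).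

Step 8. Hydroalumination may be sluggish or incomplete because the aryl ring, present as its aluminium phenoxide, is electron-rich, and forcing conditions risk over-reduction. The fallback sets the E geometry by syn-hydrometalation of the terminal alkyne and bypasses 14; it sets out from 12 and comes back at 15. Copper-catalysed anti-Markovnikov hydroboration of 12 (B2pin2, CuCl, Xantphos, NaOtBu, MeOH, THF, rt) should give (1S,2R)-1-[(1S,2E)-1-hydroxy-3-(4,4,5,5-tetramethyl-1,3,2-dioxaborolan-2-yl)prop-2-en-1-yl]-6,7-dimethoxy-1,2,3,4-tetrahydronaphthalen-2-ol F5. Suzuki–Miyaura coupling with 13 (PdCl2(dppf), K2CO3, dioxane/H2O, 60 °C) then gives 15.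

Further compounds
F1 | step 5 | ethyl 6,7-dimethoxy-2-oxo-1,2,3,4-tetrahydronaphthalene-1-carboxylate | CCOC(=O)C1C(=O)CCc2cc(OC)c(OC)cc21
F2 | step 5 | ethyl (1S,2R)-2-hydroxy-6,7-dimethoxy-1,2,3,4-tetrahydronaphthalene-1-carboxylate | CCOC(=O)[C@@H]1[C@H](O)CCc2cc(OC)c(OC)cc21
F3 | step 5 | (1S,2R)-2-hydroxy-N,6,7-trimethoxy-N-methyl-1,2,3,4-tetrahydronaphthalene-1-carboxamide | CON(C)C(=O)[C@@H]1[C@H](O)CCc2cc(OC)c(OC)cc21
F4 | step 5 | 1-[(1S,2R)-2-hydroxy-6,7-dimethoxy-1,2,3,4-tetrahydronaphthalen-1-yl]-3-(trimethylsilyl)prop-2-yn-1-one | C[Si](C)(C)C#CC(=O)[C@@H]1[C@H](O)CCc2cc(OC)c(OC)cc21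
F0 | step 4 | none | none
F5 | step 8 | (1S,2R)-1-[(1S,2E)-1-hydroxy-3-(4,4,5,5-tetramethyl-1,3,2-dioxaborolan-2-yl)prop-2-en-1-yl]-6,7-dimethoxy-1,2,3,4-tetrahydronaphthalen-2-ol | COc1cc2c(cc1OC)[C@H]([C@@H](O)/C=C/B1OC(C)(C)C(C)(C)O1)[C@H](O)CC2
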